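Everything hangs on cutting the C2–C3 bond of ring C. C2 carries only hydrogen, O1 and the phenyl group, so in retrosynthesis it is the CH2 of a benzyl ether attached to the C8a oxygen of ring A. C3 is the α-carbon of the C4 ketone and can be brought in as a diazo carbon. With a chiral dirhodium carboxylate the aryl diazomethyl ketone loses nitrogen and the carbenoid inserts into one of the two enantiotopic benzylic C–H bonds. This one operation makes C2–C3, closes ring C and fixes (2S). The precursor is a 2-benzyloxyaryl diazomethyl ketone that already bears the C8 benzyl group. The free C6 position takes up the triphenol side chain at the end.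

Key step: step 7

**Numbering.** Flavanone numbering is O1, C2, C3, C4, C4a, C5 to C8, C8a; ring A is the benzo ring and ring C the pyranone. The ring on the C8 methylene is the C8 side ring, and its oxygen is O2''. In the C6 side chain, ring D is bonded to the C6 methylene, ring E is the middle ring and ring F the terminal ring.

**Structure check.**
- C2 is the only stereocentre. With O1 > phenyl carbon > C3 > H, the SMILES descriptor reads S.
- Ring D carries the C6 methylene ortho and the ring E methylene para to its OH.
- Ring E is a phenol benzylated at both ortho positions.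

**Design of the precursor.**
- (a) O5 is the only methyl ether. Beside the carbenoid it offers just primary C–H bonds and no group able to migrate from an oxonium ylide. In the product it lies peri to the C4 carbonyl, where BCl3 removes it by chelation at or below 0 °C.
- (b) O7 and O2'' are benzyl ethers. They are out of reach of C3 and are cleaved by neutral hydrogenolysis. No exhaustive BBr3-type demethylation is needed, which would also attack the benzylic C2–O1 bond and endanger C2.
- (c) Ring A is carried through a mirror-symmetric intermediate with two equivalent benzyloxy groups flanking the C8 benzyl group. Acylation can then give only one ketone, and O1 necessarily sits beside C8.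
- (d) The diazoketone comes from the methyl ketone by diazo transfer, so no decarboxylation-prone acid, acid chloride or diazomethane is used.

Assumption: the absolute sense of induction of Rh2(PTTL)4 on this substrate cannot be derived from first principles. The route is written for whichever catalyst enantiomer a pilot run shows to be the one that replaces the pro-S hydrogen.

## Route

Step 1
Reactants: 1 2-hydroxy-4,6-dimethoxybenzaldehyde
Product: 2 2,6-dihydroxy-4-methoxybenzaldehyde
Conditions: AlCl3 (4 equiv), CH2Cl2, 0 °C to reflux; then 1 M aq HCl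
Reagents that add atoms: none
Why: Chelation-controlled Lewis-acid ether cleavage, in which aluminium binds the formyl oxygen together with the neighbouring methoxy oxygen so that chloride dealkylates only the ortho methyl ether, while the para methoxy group (the later O5 methyl ether) cannot chelate and is kept.

Step 2
Reactants: 2 2,6-dihydroxy-4-methoxybenzaldehyde; 3 benzyl bromide
Product: 4 2,6-bis(benzyloxy)-4-methoxybenzaldehyde
Conditions: 3 (2.5 equiv), K2CO3, DMF, 60 °C
Reagents that add atoms: none
Why: Exhaustive Williamson etherification of both phenols needs no selectivity, the two benzyl ethers stay equivalent, and step 5 decides which one becomes O1–C2–phenyl and which one protects O7.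

Step 3
Reactants: 4 2,6-bis(benzyloxy)-4-methoxybenzaldehyde; 5 1-(benzyloxy)-2-bromobenzene
Product: 7 [2,6-bis(benzyloxy)-4-methoxyphenyl][2-(benzyloxy)phenyl]methanol (racemic), via aryl Grignard reagent 6 (not isolated)
Conditions: 5, Mg turnings, cat. I2, THF, reflux; then 4, THF, 0 °C to rt; aq NH4Cl
Reagents that add atoms: none
Why: Grignard addition of an aryl nucleophile to a non-enolisable aldehyde that has no acidic proton left, the carbinol centre being formed as a racemate and erased in step 4.

Step 4
Reactants: 7 [2,6-bis(benzyloxy)-4-methoxyphenyl][2-(benzyloxy)phenyl]methanol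
Product: 8 1,3-bis(benzyloxy)-2-[2-(benzyloxy)benzyl]-5-methoxybenzene
Conditions: Et3SiH (3 equiv), CF3CO2H (5 equiv), CH2Cl2, −40 to 0 °C
Reagents that add atoms: none
Why: Ionic hydrogenation, in which the carbinol ionises at low temperature to a diarylmethyl cation stabilised by four alkoxy groups, Et3SiH traps it by hydride transfer, and aryl benzyl ethers tolerate the brief cold exposure to CF3CO2H.

Step 5
Reactants: 8 1,3-bis(benzyloxy)-2-[2-(benzyloxy)benzyl]-5-methoxybenzene
Product: 9 1-{2,4-bis(benzyloxy)-3-[2-(benzyloxy)benzyl]-6-methoxyphenyl}ethan-1-one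
Conditions: AcOH (1.5 equiv) premixed with (CF3CO)2O (1.4 equiv), CH2Cl2, 0 °C to rt
Reagents that add atoms: acetic acid, CC(=O)O
Why: Friedel–Crafts acylation by acetyl trifluoroacetate without a metal Lewis acid (hence no chelation-driven ether cleavage), in which the 1,3,5-trioxygenated ring A of 8 is far more nucleophilic than any other ring and its two free carbons are related by a mirror plane, so only one ketone can form, with the acyl carbon (C4) between the methoxy group (O5) and a benzyloxy group (O1) that itself neighbours the C8 benzyl group.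

Step 6
Reactants: 9 1-{2,4-bis(benzyloxy)-3-[2-(benzyloxy)benzyl]-6-methoxyphenyl}ethan-1-one
Product: 11 1-{2,4-bis(benzyloxy)-3-[2-(benzyloxy)benzyl]-6-methoxyphenyl}-2-diazoethan-1-one, via trifluoroacetyl diketone 10 (not isolated)
Conditions: LiN(SiMe3)2, THF, −78 °C; CF3CO2CH2CF3; 1 M aq HCl; crude 10, p-ABSA, Et3N, H2O (1 equiv), MeCN, rt
Reagents that add atoms: 4-acetamidobenzenesulfonyl azide (p-ABSA), CC(=O)Nc1ccc(cc1)S(=O)(=O)N=[N+]=[N-]
Why: Detrifluoroacetylative Regitz diazo transfer, in which the kinetic lithium enolate is trifluoroacetylated, the activated 1,3-diketone 10 accepts the diazo group from the sulfonyl azide, and the trifluoroacetyl group leaves on the sulfonamide nitrogen to give the terminal diazoketone.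

Step 7
Reactants: 11 1-{2,4-bis(benzyloxy)-3-[2-(benzyloxy)benzyl]-6-methoxyphenyl}-2-diazoethan-1-one
Product: 12 (2S)-7-(benzyloxy)-8-[2-(benzyloxy)benzyl]-5-methoxy-2-phenylchroman-4-one
Conditions: Rh2(PTTL)4 (PTTL = N-phthaloyl-tert-leucinate, 2 mol %, using the enantiomer that gives the 2S configuration), 4 Å molecular sieves, CH2Cl2, 0 °C, slow addition of 11 at high dilution
Reagents that add atoms: none
Why: The divalent rhodium dimer Rh2(PTTL)4 expels N2 from 11 and gives an electrophilic carbenoid at C3, which inserts in a concerted, asynchronous, hydride-transfer-like three-centre event into a C–H bond of the O1–CH2Ph group and releases the catalyst. The closest known reaction type is the chroman-4-one synthesis by intramolecular C–H insertion of 2-alkoxyaryl diazoketones under chiral dirhodium carboxylate catalysis. Ring C closes as a six-membered ring by 1,6-insertion (C3, C4, C4a, C8a, O1, C2), the ring-closing bond being C2–C3. C2 is the only new stereocentre and is controlled by the catalyst alone: the wall of phthalimido groups lets the carbenoid reach only one of the two enantiotopic benzylic hydrogens, insertion goes with retention, and replacement of the pro-S hydrogen gives (2S). The step needs site selectivity over capture of the carbenoid by O1 (oxonium ylide, then 1,2-shift of benzyl), over reaction at the O5 methyl group and over addition to the phenyl ring; the substrate secures it because the target C–H bonds are activated by both oxygen and phenyl, O1 is a weakly basic aryl oxygen conjugated to the ketone, the O5 methyl group has only primary C–H bonds and cannot migrate, and the benzyl ethers on O7 and O2'' and the C8 methylene cannot reach C3 through any unstrained ring. The neutral medium at 0 °C gives the new centre no path to retro-oxa-Michael opening.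

Step 8
Reactants: 12 (2S)-7-(benzyloxy)-8-[2-(benzyloxy)benzyl]-5-methoxy-2-phenylchroman-4-one
Product: 13 (2S)-7-hydroxy-8-(2-hydroxybenzyl)-5-methoxy-2-phenylchroman-4-one
Conditions: H2 (1 atm), Pd/C (10 wt %), EtOAc–EtOH, rt
Reagents that add atoms: none
Why: Catalytic hydrogenolysis of the two primary aryl benzyl ethers under neutral conditions is much faster than cleavage of the cyclic secondary C2–O1 bond or reduction of the conjugated C4 ketone, and no acid or base is present that could open ring C, so (2S) is kept.

Step 9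
Reactants: 13 (2S)-7-hydroxy-8-(2-hydroxybenzyl)-5-methoxy-2-phenylchroman-4-one
Product: 14 (2S)-5,7-dihydroxy-8-(2-hydroxybenzyl)-2-phenylchroman-4-one
Conditions: BCl3 (4 equiv), CH2Cl2, −78 to 0 °C; then ice-water
Reagents that add atoms: none
Why: Chelation-assisted demethylation, in which BCl3 forms a six-membered boron chelate between the C4 carbonyl oxygen and O5 and chloride removes the methyl group by SN2 attack at low temperature, a process that touches neither C2–O1 nor C3 and leaves (2S) intact.

Step 10
Reactants: 15 4-bromo-2-(hydroxymethyl)phenol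
Product: 16 6-bromo-2,2-dimethyl-4H-1,3-benzodioxine
Conditions: 2,2-dimethoxypropane, cat. p-TsOH·H2O, acetone, rt
Reagents that add atoms: 2,2-dimethoxypropane, COC(C)(C)OC
Why: Acid-catalysed transketalisation ties the phenol and the benzylic alcohol of ring D into one six-membered acetonide that is inert to organolithium reagents, hydride and hot alkali.

Step 11
Reactants: 17 2,2'-methylenediphenol
Product: 18 2-hydroxy-3-(2-hydroxybenzyl)benzaldehyde
Conditions: MgCl2 (anhydrous), Et3N, paraformaldehyde (limiting), MeCN, reflux; then 1 M aq HCl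
Reagents that add atoms: paraformaldehyde (as formaldehyde), C=O
Why: Casnati–Skattebøl ortho-formylation, in which the magnesium phenoxide delivers coordinated formaldehyde only to the carbon ortho to its own oxygen and a second formaldehyde oxidises the benzylic alkoxide by hydride transfer, the two rings being equivalent so that only one monoaldehyde exists and limiting formaldehyde holds the reaction at that stage, with unreacted 17 recycled.

Step 12
Reactants: 16 6-bromo-2,2-dimethyl-4H-1,3-benzodioxine; 18 2-hydroxy-3-(2-hydroxybenzyl)benzaldehyde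
Product: 20 2-[(2,2-dimethyl-4H-1,3-benzodioxin-6-yl)(hydroxy)methyl]-6-(2-hydroxybenzyl)phenol (racemic), via aryllithium 19 (not isolated)
Conditions: 16 (3.3 equiv), n-BuLi (3.2 equiv), THF, −78 °C; then 18, −78 to 0 °C; aq NH4Cl
Reagents that add atoms: none
Why: Bromine–lithium exchange followed by 1,2-addition to the aldehyde, two equivalents of 19 being spent on the phenol protons, the acetonide being stable to the base, and the new carbinol centre being racemic and removed in step 13.

Step 13
Reactants: 20 2-[(2,2-dimethyl-4H-1,3-benzodioxin-6-yl)(hydroxy)methyl]-6-(2-hydroxybenzyl)phenol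
Product: 22 2-[(2,2-dimethyl-4H-1,3-benzodioxin-6-yl)methyl]-6-(2-hydroxybenzyl)phenol, via ortho-quinone methide 21 (not isolated)
Conditions: NaBH4 (excess), 1 M aq NaOH, i-PrOH, reflux
Reagents that add atoms: none
Why: Base-induced 1,4-elimination of water from the ortho-hydroxybenzhydrol gives the aryl-stabilised ortho-quinone methide 21, which NaBH4 reduces irreversibly by conjugate hydride addition (the known deoxygenation of ortho- and para-hydroxybenzylic alcohols by NaBH4 in hot alkali), and the acid-labile acetonide is safe in this medium.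

Step 14
Reactants: 22 2-[(2,2-dimethyl-4H-1,3-benzodioxin-6-yl)methyl]-6-(2-hydroxybenzyl)phenol
Product: 23 4-[2-hydroxy-3-(2-hydroxybenzyl)benzyl]-2-(hydroxymethyl)phenol
Conditions: 1 M aq HCl, THF, rt
Reagents that add atoms: none
Why: Mild aqueous acid hydrolysis of the aryl alkyl ketal releases acetone and the salicyl alcohol at room temperature, below the threshold at which the product would ionise and oligomerise.

Step 15
Reactants: 14 (2S)-5,7-dihydroxy-8-(2-hydroxybenzyl)-2-phenylchroman-4-one; 23 4-[2-hydroxy-3-(2-hydroxybenzyl)benzyl]-2-(hydroxymethyl)phenol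
Product: 25 (2S)-5,7-dihydroxy-6-{2-hydroxy-5-[2-hydroxy-3-(2-hydroxybenzyl)benzyl]benzyl}-8-(2-hydroxybenzyl)-2-phenylchroman-4-one, via ortho-quinone methide 24 (not isolated)
Conditions: ZnCl2 (anhydrous, 2 equiv), 1,4-dioxane, 70 °C, slow addition of 23
Reagents that add atoms: none
Why: ZnCl2 ionises the ortho-hydroxybenzylic alcohol of 23 to the ortho-quinone methide 24, and C6 of 14, the only unsubstituted carbon of the phloroglucinol-type ring A and by far the most nucleophilic arene position present, adds to its methylene carbon in a Friedel–Crafts-type conjugate addition with rearomatisation of both rings, while C2 is not involved and base is absent.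

## Compound list

1 | 2-hydroxy-4,6-dimethoxybenzaldehyde | COc1cc(O)c(C=O)c(OC)c1 | starting material
2 | 2,6-dihydroxy-4-methoxybenzaldehyde | COc1cc(O)c(C=O)c(O)c1 | intermediate
3 | benzyl bromide | BrCc1ccccc1 | starting material
4 | 2,6-bis(benzyloxy)-4-methoxybenzaldehyde | COc1cc(OCc2ccccc2)c(C=O)c(OCc2ccccc2)c1 | intermediate
5 | 1-(benzyloxy)-2-bromobenzene | Brc1ccccc1OCc1ccccc1 | starting material
6 | [2-(benzyloxy)phenyl]magnesium bromide | Br[Mg]c1ccccc1OCc1ccccc1 | intermediate
7 | [2,6-bis(benzyloxy)-4-methoxyphenyl][2-(benzyloxy)phenyl]methanol (racemic) | COc1cc(OCc2ccccc2)c(C(O)c2ccccc2OCc2ccccc2)c(OCc2ccccc2)c1 | intermediate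
8 | 1,3-bis(benzyloxy)-2-[2-(benzyloxy)benzyl]-5-methoxybenzene | COc1cc(OCc2ccccc2)c(Cc2ccccc2OCc2ccccc2)c(OCc2ccccc2)c1 | intermediate
9 | 1-{2,4-bis(benzyloxy)-3-[2-(benzyloxy)benzyl]-6-methoxyphenyl}ethan-1-one | CC(=O)c1c(OC)cc(OCc2ccccc2)c(Cc2ccccc2OCc2ccccc2)c1OCc1ccccc1 | intermediate
10 | 1-{2,4-bis(benzyloxy)-3-[2-(benzyloxy)benzyl]-6-methoxyphenyl}-4,4,4-trifluorobutane-1,3-dione | O=C(CC(=O)C(F)(F)F)c1c(OC)cc(OCc2ccccc2)c(Cc2ccccc2OCc2ccccc2)c1OCc1ccccc1 | intermediate
11 | 1-{2,4-bis(benzyloxy)-3-[2-(benzyloxy)benzyl]-6-methoxyphenyl}-2-diazoethan-1-one | [N-]=[N+]=CC(=O)c1c(OC)cc(OCc2ccccc2)c(Cc2ccccc2OCc2ccccc2)c1OCc1ccccc1 | intermediate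
12 | (2S)-7-(benzyloxy)-8-[2-(benzyloxy)benzyl]-5-methoxy-2-phenylchroman-4-one | O=C1C[C@@H](c2ccccc2)Oc2c(Cc3ccccc3OCc3ccccc3)c(OCc3ccccc3)cc(OC)c21 | intermediate
13 | (2S)-7-hydroxy-8-(2-hydroxybenzyl)-5-methoxy-2-phenylchroman-4-one | O=C1C[C@@H](c2ccccc2)Oc2c(Cc3ccccc3O)c(O)cc(OC)c21 | intermediate
14 | (2S)-5,7-dihydroxy-8-(2-hydroxybenzyl)-2-phenylchroman-4-one | O=C1C[C@@H](c2ccccc2)Oc2c(Cc3ccccc3O)c(O)cc(O)c21 | intermediate
15 | 4-bromo-2-(hydroxymethyl)phenol (5-bromo-2-hydroxybenzyl alcohol) | OCc1cc(Br)ccc1O | starting material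
16 | 6-bromo-2,2-dimethyl-4H-1,3-benzodioxine | CC1(C)OCc2cc(Br)ccc2O1 | intermediate
17 | 2,2'-methylenediphenol | Oc1ccccc1Cc1ccccc1O | starting material
18 | 2-hydroxy-3-(2-hydroxybenzyl)benzaldehyde | O=Cc1cccc(Cc2ccccc2O)c1O | intermediate
19 | (2,2-dimethyl-4H-1,3-benzodioxin-6-yl)lithium | [Li]c1ccc2OC(C)(C)OCc2c1 | intermediate
20 | 2-[(2,2-dimethyl-4H-1,3-benzodioxin-6-yl)(hydroxy)methyl]-6-(2-hydroxybenzyl)phenol (racemic) | CC1(C)OCc2cc(C(O)c3cccc(Cc4ccccc4O)c3O)ccc2O1 | intermediate
21 | 6-[(2,2-dimethyl-4H-1,3-benzodioxin-6-yl)methylidene]-2-(2-hydroxybenzyl)cyclohexa-2,4-dien-1-one | CC1(C)OCc2cc(C=C3C=CC=C(Cc4ccccc4O)C3=O)ccc2O1 | intermediate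
22 | 2-[(2,2-dimethyl-4H-1,3-benzodioxin-6-yl)methyl]-6-(2-hydroxybenzyl)phenol | CC1(C)OCc2cc(Cc3cccc(Cc4ccccc4O)c3O)ccc2O1 | intermediate
23 | 4-[2-hydroxy-3-(2-hydroxybenzyl)benzyl]-2-(hydroxymethyl)phenol | OCc1cc(Cc2cccc(Cc3ccccc3O)c2O)ccc1O | intermediate
24 | 4-[2-hydroxy-3-(2-hydroxybenzyl)benzyl]-6-methylidenecyclohexa-2,4-dien-1-one | C=C1C=C(Cc2cccc(Cc3ccccc3O)c2O)C=CC1=O | intermediate
25 | (2S)-5,7-dihydroxy-6-{2-hydroxy-5-[2-hydroxy-3-(2-hydroxybenzyl)benzyl]benzyl}-8-(2-hydroxybenzyl)-2-phenylchroman-4-one (CNP0107650.1) | O=C1C[C@@H](c2ccccc2)Oc2c(Cc3ccccc3O)c(O)c(Cc3cc(Cc4cccc(Cc5ccccc5O)c4O)ccc3O)c(O)c21 | target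

## Step count and risks

Total step count: 15. Longest linear sequence: 10 (steps 1 to 9, then step 15).

**Step 7 (highest risk).**
- What may go wrong: the O1 lone pair may capture the carbenoid, after which benzyl migrates. Discrimination between the two enantiotopic hydrogens may also be only moderate, since acceptor-only carbenoids are very reactive.
- Fallback: it sets out from methyl ketone 9 and comes back at flavanone 12. MgBr2·OEt2 in toluene–Et2O at reflux removes the benzyl ether that can chelate with the ketone (benzyl leaves faster than the equally chelated methyl) and gives the ortho-hydroxy ketone F1. Heating with Me2NCH(OMe)2 in toluene gives the enaminone F2, which closes with HCl in CH2Cl2 to the chromone F3. PhB(OH)2 is then added in conjugate fashion under Pd(OCOCF3)2 and the t-BuPyOX antipode that leads to the (2S) series (NH4PF6, H2O, ClCH2CH2Cl, 60 °C). This is a known asymmetric 1,4-addition to chromones, and it delivers 12.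

**Step 15.**
- What may go wrong: the quinone methide may condense with the phenol rings of its own precursor. The C2 configuration may erode slowly through Lewis-acid-assisted opening of ring C at 70 °C.
- Fallback: it sets out from 12 and 23 and comes back at target 25. NIS with catalytic CF3CO2H in MeCN at 0 °C iodinates the only free ring A carbon of 12 to the 6-iodoflavanone F4. In parallel, 23 is O-benzylated at its three phenols (3, K2CO3, acetone) to the tribenzyl ether alcohol F5. SOCl2 in CH2Cl2 converts this into the benzylic chloride F6, and Zn dust with LiCl in THF gives the benzylic zinc chloride F7. Negishi coupling of F4 with F7 (Pd(OAc)2, SPhos, THF, rt) forms the C6–CH2 bond under neutral conditions and gives the fully protected flavanone F8. Hydrogenolysis (H2, Pd/C) gives the 5-O-methyl ether F9, and BCl3 as in step 9 gives 25.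

**Step 13.**
- What may go wrong: loss of hydroxide from the phenoxide may be too slow, so that conversion stalls. The quinone methide may also dimerise before hydride reaches it.
- Fallback: it replaces steps 12 and 13, sets out from 18 and 16, and comes back at 22. Boc2O, i-Pr2NEt and catalytic DMAP in CH2Cl2 convert 18 into the bis(tert-butyl carbonate) aldehyde F10. Compound 16 and Mg in THF give the aryl Grignard reagent F11. One equivalent of F11 is added to F10 at −78 °C and gives a magnesium alkoxide that takes over the neighbouring Boc group. The freed phenoxide expels tert-butyl carbonate below room temperature. The resulting carbonate-bearing quinone methide F12 is reduced in the same flask by LiBH4 to the mono(tert-butyl carbonate) F13. K2CO3 in MeOH removes the last carbonate and gives 22. This is the known anionic generation of ortho-quinone methides from O-Boc salicylaldehydes.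

## Further compounds

F1 | step 7 | 1-{4-(benzyloxy)-3-[2-(benzyloxy)benzyl]-2-hydroxy-6-methoxyphenyl}ethan-1-one | CC(=O)c1c(OC)cc(OCc2ccccc2)c(Cc2ccccc2OCc2ccccc2)c1O
F2 | step 7 | (E)-1-{4-(benzyloxy)-3-[2-(benzyloxy)benzyl]-2-hydroxy-6-methoxyphenyl}-3-(dimethylamino)prop-2-en-1-one | CN(C)/C=C/C(=O)c1c(OC)cc(OCc2ccccc2)c(Cc2ccccc2OCc2ccccc2)c1O
F3 | step 7 | 7-(benzyloxy)-8-[2-(benzyloxy)benzyl]-5-methoxy-4H-chromen-4-one | O=c1ccoc2c(Cc3ccccc3OCc3ccccc3)c(OCc3ccccc3)cc(OC)c12
F4 | step 15 | (2S)-7-(benzyloxy)-8-[2-(benzyloxy)benzyl]-6-iodo-5-methoxy-2-phenylchroman-4-one | O=C1C[C@@H](c2ccccc2)Oc2c(Cc3ccccc3OCc3ccccc3)c(OCc3ccccc3)c(I)c(OC)c21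
F5 | step 15 | (2-(benzyloxy)-5-{2-(benzyloxy)-3-[2-(benzyloxy)benzyl]benzyl}phenyl)methanol | OCc1cc(Cc2cccc(Cc3ccccc3OCc3ccccc3)c2OCc2ccccc2)ccc1OCc1ccccc1
F6 | step 15 | 1-(benzyloxy)-4-{2-(benzyloxy)-3-[2-(benzyloxy)benzyl]benzyl}-2-(chloromethyl)benzene | ClCc1cc(Cc2cccc(Cc3ccccc3OCc3ccccc3)c2OCc2ccccc2)ccc1OCc1ccccc1
F7 | step 15 | (2-(benzyloxy)-5-{2-(benzyloxy)-3-[2-(benzyloxy)benzyl]benzyl}benzyl)zinc chloride | Cl[Zn]Cc1cc(Cc2cccc(Cc3ccccc3OCc3ccccc3)c2OCc2ccccc2)ccc1OCc1ccccc1
F8 | step 15 | (2S)-7-(benzyloxy)-8-[2-(benzyloxy)benzyl]-6-(2-(benzyloxy)-5-{2-(benzyloxy)-3-[2-(benzyloxy)benzyl]benzyl}benzyl)-5-methoxy-2-phenylchroman-4-one | O=C1C[C@@H](c2ccccc2)Oc2c(Cc3ccccc3OCc3ccccc3)c(OCc3ccccc3)c(Cc3cc(Cc4cccc(Cc5ccccc5OCc5ccccc5)c4OCc4ccccc4)ccc3OCc3ccccc3)c(OC)c21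
F9 | step 15 | (2S)-7-hydroxy-6-{2-hydroxy-5-[2-hydroxy-3-(2-hydroxybenzyl)benzyl]benzyl}-8-(2-hydroxybenzyl)-5-methoxy-2-phenylchroman-4-one | O=C1C[C@@H](c2ccccc2)Oc2c(Cc3ccccc3O)c(O)c(Cc3cc(Cc4cccc(Cc5ccccc5O)c4O)ccc3O)c(OC)c21
F10 | step 13 | tert-butyl 2-{2-[(tert-butoxycarbonyl)oxy]benzyl}-6-formylphenyl carbonate | O=Cc1cccc(Cc2ccccc2OC(=O)OC(C)(C)C)c1OC(=O)OC(C)(C)C
F11 | step 13 | (2,2-dimethyl-4H-1,3-benzodioxin-6-yl)magnesium bromide | Br[Mg]c1ccc2OC(C)(C)OCc2c1
F12 | step 13 | tert-butyl 2-({5-[(2,2-dimethyl-4H-1,3-benzodioxin-6-yl)methylidene]-6-oxocyclohexa-1,3-dien-1-yl}methyl)phenyl carbonate | CC1(C)OCc2cc(C=C3C=CC=C(Cc4ccccc4OC(=O)OC(C)(C)C)C3=O)ccc2O1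
F13 | step 13 | tert-butyl 2-{3-[(2,2-dimethyl-4H-1,3-benzodioxin-6-yl)methyl]-2-hydroxybenzyl}phenyl carbonate | CC1(C)OCc2cc(Cc3cccc(Cc4ccccc4OC(=O)OC(C)(C)C)c3O)ccc2O1
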